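**Plan**

- Numbering used throughout: the target is named as a hexadeca-10,14-diene-5,12-dione; C16 is the benzylic CH2 on the 5-hydroxy-2-methoxy-3-methylphenyl ring, C6 is the stereocentre, C2 carries the tertiary hydroxyl.
- Retrosynthetic cuts, in order: C15–C16 together with C14–CH3 (key step), C4–C5 (Weinreb ketone synthesis), C12–C13 (propargylation), C9–C10 (B-alkyl Suzuki coupling), C6–C7 (Evans allylation).
- Enabling feature: the 14E olefin carries its C14 methyl cis to the benzylic C16 and is separated from C12 by the C13 methylene. This is the pattern left by syn addition of methyl and metal to a terminal C14≡C15 alkyne, followed by exchange of the metal for the benzylic carbon of the benzene ring. A homopropargylic C12 carbinol and a C5 Weinreb amide keep both ketones latent during that event.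
- Forward order: the chain is grown from C6 to C15 (allylation, Weinreb amide, hydroboration/Suzuki coupling with Z-3-iodobutenol, oxidation, propargylation). The arene is made as a benzylic chloride by directed ortho-lithiation. The two are joined in the key step; then the C1–C4 tail is added, C12 is oxidised and the silyl groups are removed.
- Stereochemistry: 6R from the Evans auxiliary; 10Z from hydroxyl-directed trans-hydroalumination/iodination and a stereoretentive coupling; 14E from the syn carbometalation.

Key step: step 10

Remark: the carbinol carbon made in step 9 (C12 of the target chain) is carried as both epimers, because step 13 turns it into the ketone; compounds 19, 20, 21 and 25 are therefore drawn without configuration at that carbon.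

**Route**

Step 1
Reactants: 1 4-methoxy-3-methylphenol
Product: 2 triisopropyl(4-methoxy-3-methylphenoxy)silane
Conditions: i-Pr3SiCl, imidazole, DMF, rt
Reagents that add atoms: triisopropylsilyl chloride, CC(C)[Si](Cl)(C(C)C)C(C)C
Why: Imidazole-promoted silylation of the phenol; the bulky triisopropylsilyl group shields both positions next to its oxygen against lithiation in step 2 and should survive every later step until the fluoride treatment of step 14.

Step 2
Reactants: 2 triisopropyl(4-methoxy-3-methylphenoxy)silane
Product: 4 [2-methoxy-3-methyl-5-(triisopropylsilyloxy)phenyl]methanol, via aryllithium 3 (not isolated)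
Conditions: n-BuLi, TMEDA, Et2O, 0 °C to rt; (CH2O)n, THF, −78 °C to rt; sat. aq. NH4Cl
Reagents that add atoms: formaldehyde (from paraformaldehyde), C=O
Why: Directed ortho-metalation, in which the methoxy group guides n-BuLi/TMEDA to its only free neighbouring ring position (the other neighbour carries the methyl group and the silyloxy group is a poor, hindered director), followed by hydroxymethylation of the aryllithium with formaldehyde.

Step 3
Reactants: 4 [2-methoxy-3-methyl-5-(triisopropylsilyloxy)phenyl]methanol
Product: 5 [3-(chloromethyl)-4-methoxy-5-methylphenoxy]triisopropylsilane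
Conditions: N-chlorosuccinimide, PPh3, THF, 0 °C to rt
Reagents that add atoms: N-chlorosuccinimide, O=C1CCC(=O)N1Cl
Why: Appel-type chlorination through the alkoxyphosphonium chloride should convert the primary benzylic alcohol into the chloride under neutral conditions that leave the aryl silyl ether intact.

Step 4
Reactants: 6 (4S)-4-benzyl-3-propanoyl-1,3-oxazolidin-2-one, 7 allyl iodide
Product: 9 (4S)-4-benzyl-3-[(2R)-2-methylpent-4-enoyl]-1,3-oxazolidin-2-one, via sodium Z-enolate 8 (not isolated)
Conditions: NaN(SiMe3)2, THF, −78 °C; then 7, −78 to −45 °C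
Reagents that add atoms: none
Why: Evans asymmetric alkylation, in which the chelated sodium Z-enolate is allylated on the face away from the C4 benzyl group of the auxiliary, setting the R-configured methyl-bearing carbon that becomes C6 of the target.

Step 5
Reactants: 9 (4S)-4-benzyl-3-[(2R)-2-methylpent-4-enoyl]-1,3-oxazolidin-2-one
Product: 10 (2R)-N-methoxy-N,2-dimethylpent-4-enamide
Conditions: MeNHOMe·HCl, AlMe3, CH2Cl2, 0 °C to rt; dilute aq. HCl work-up
Reagents that add atoms: N,O-dimethylhydroxylamine hydrochloride, CNOC.Cl
Why: Weinreb transamidation with the aluminium amide cleaves the exocyclic acyl–N bond without enolisation, so the stereocentre should be kept and the auxiliary released for recovery.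

Step 6
Reactants: 11 but-2-yn-1-ol
Product: 13 (2Z)-3-iodobut-2-en-1-ol, via cyclic alkenylalanate 12 (not isolated)
Conditions: NaAlH2(OCH2CH2OMe)2, Et2O, 0 °C to rt; EtOAc; then I2, THF, −78 to 0 °C
Reagents that add atoms: iodine, II
Why: Hydroxyl-directed trans-hydroalumination of the propargylic alcohol places aluminium on C3 cis to the CH2O arm inside a five-membered alkoxyalanate, and iodinolysis with retention should give the Z vinyl iodide.

Step 7
Reactants: 10 (2R)-N-methoxy-N,2-dimethylpent-4-enamide, 13 (2Z)-3-iodobut-2-en-1-ol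
Product: 15 (2R,6Z)-8-hydroxy-N-methoxy-N,2,6-trimethyloct-6-enamide, via B-alkyl-9-BBN adduct 14 (not isolated)
Conditions: 9-BBN, THF, 0 °C to rt; then aq. Cs2CO3, 13, PdCl2(dppf) (5 mol%), AsPh3, DMF, rt
Reagents that add atoms: none
Why: Anti-Markovnikov hydroboration of the terminal olefin with 9-BBN followed by B-alkyl Suzuki–Miyaura coupling, which proceeds with retention at the vinyl iodide and so should deliver the 10Z trisubstituted olefin of the target while tolerating the Weinreb amide and the free hydroxyl.

Step 8
Reactants: 15 (2R,6Z)-8-hydroxy-N-methoxy-N,2,6-trimethyloct-6-enamide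
Product: 16 (2R,6Z)-N-methoxy-N,2,6-trimethyl-8-oxooct-6-enamide
Conditions: TEMPO (10 mol%), PhI(OAc)2, CH2Cl2, 0 °C to rt
Reagents that add atoms: none
Why: TEMPO/PhI(OAc)2 oxidation (oxoammonium mechanism) takes the primary allylic alcohol to the enal under near-neutral conditions that should not isomerise the Z olefin and do not touch the Weinreb amide.

Step 9
Reactants: 16 (2R,6Z)-N-methoxy-N,2,6-trimethyl-8-oxooct-6-enamide, 17 propargyl bromide
Product: 19 (2R,6Z)-8-hydroxy-N-methoxy-N,2,6-trimethylundec-6-en-10-ynamide (both C8 epimers), via allenylzinc bromide 18 (not isolated)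
Conditions: Zn dust, THF, 0 °C to rt; sat. aq. NH4Cl
Reagents that add atoms: none
Why: Barbier propargylation, in which allenylzinc bromide formed in situ adds through an SE2′ six-membered transition state to the aldehyde only (the Weinreb amide is inert to organozinc reagents), giving the homopropargylic alcohol whose new carbinol centre needs no control because it is oxidised in step 13.

Step 10
Reactants: 19 (2R,6Z)-8-hydroxy-N-methoxy-N,2,6-trimethylundec-6-en-10-ynamide, 5 [3-(chloromethyl)-4-methoxy-5-methylphenoxy]triisopropylsilane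
Product: 21 (2R,6Z,10E)-8-hydroxy-N-methoxy-12-[2-methoxy-3-methyl-5-(triisopropylsilyloxy)phenyl]-N,2,6,10-tetramethyldodeca-6,10-dienamide, via E-alkenyldimethylalane 20 (not isolated)
Conditions: AlMe3 (5 equiv), Cp2ZrCl2 (0.5 equiv), CH2Cl2, 0 °C to rt (no heating); volatiles removed in vacuo; then 5 (1.2 equiv), Pd(PPh3)4 (5 mol%), THF, rt; aq. potassium sodium tartrate
Reagents that add atoms: trimethylaluminium, C[Al](C)C
Why: After AlMe3 has turned the carbinol into its aluminium alkoxide, zirconocene-catalysed syn-methylalumination (Negishi carboalumination) adds methyl to the internal alkyne carbon and the metal to the CH terminus, so that 20 carries aluminium cis to the new methyl; zerovalent palladium then inserts into the benzylic C–Cl bond of 5, the alkenyl group rather than methyl is transferred from aluminium, and reductive elimination forms the benzylic CH2–CH= bond with retention of olefin geometry. The closest known reaction type is exactly this one-pot carboalumination and palladium- or nickel-catalysed coupling of the alkenylalane with a benzylic chloride, an established way to attach E-configured prenyl-type chains to oxygenated arenes. No ring is closed and no stereocentre is created; the stereochemical element set here is the 14E olefin, fixed by the syn addition. The step needs regioselectivity (methyl to C14, metal to C15), which the terminal position of the alkyne and the bulk of the zirconocene secure, and it needs geometric integrity of 20, which is kept by working at or below room temperature so that the homopropargylic aluminium alkoxide cannot drive the slow chelation-controlled isomerisation of the alkenylalane. Chemoselectivity rests on the Weinreb amide, which stands in for the C5 ketone because AlMe3 only coordinates to it, on the inertness of the trisubstituted 10Z olefin to carbometalation, and on removal of excess AlMe3 before the palladium stage so that methyl transfer to 5 is suppressed.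

Step 11
Reactants: 22 4-bromo-2-methylbutan-2-ol
Product: 23 [(4-bromo-2-methylbutan-2-yl)oxy]triethylsilane
Conditions: Et3SiOTf, 2,6-lutidine, CH2Cl2, −78 to 0 °C
Reagents that add atoms: triethylsilyl trifluoromethanesulfonate, CC[Si](CC)(CC)OS(=O)(=O)C(F)(F)F
Why: Silylation of the tertiary alcohol with the silyl triflate and a hindered pyridine base (standard silyl ether formation) masks the hydroxyl so that the bromide can be turned into a Grignard reagent.

Step 12
Reactants: 21 (2R,6Z,10E)-8-hydroxy-N-methoxy-12-[2-methoxy-3-methyl-5-(triisopropylsilyloxy)phenyl]-N,2,6,10-tetramethyldodeca-6,10-dienamide, 23 [(4-bromo-2-methylbutan-2-yl)oxy]triethylsilane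
Product: 25 (6R,10Z,14E)-12-hydroxy-16-[2-methoxy-3-methyl-5-(triisopropylsilyloxy)phenyl]-2,6,10,14-tetramethyl-2-(triethylsilyloxy)hexadeca-10,14-dien-5-one, via Grignard reagent 24 (not isolated)
Conditions: 23, Mg, THF, rt; then 21 (24 in 3.5-fold excess), THF, 0 °C to rt; sat. aq. NH4Cl
Reagents that add atoms: none
Why: Weinreb ketone synthesis, in which the first equivalent of 24 deprotonates the carbinol and addition to the amide then gives a stable five-membered magnesium chelate that collapses to the ketone only on work-up, which should prevent over-addition and enolisation of the adjacent stereocentre.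

Step 13
Reactants: 25 (6R,10Z,14E)-12-hydroxy-16-[2-methoxy-3-methyl-5-(triisopropylsilyloxy)phenyl]-2,6,10,14-tetramethyl-2-(triethylsilyloxy)hexadeca-10,14-dien-5-one
Product: 26 (6R,10Z,14E)-16-[2-methoxy-3-methyl-5-(triisopropylsilyloxy)phenyl]-2,6,10,14-tetramethyl-2-(triethylsilyloxy)hexadeca-10,14-diene-5,12-dione
Conditions: Dess–Martin periodinane, NaHCO3, CH2Cl2, 0 °C
Reagents that add atoms: none
Why: Dess–Martin oxidation under bicarbonate buffering turns the allylic carbinol into the C12 ketone without acid or base, so the 14E olefin should stay out of conjugation, the 10Z enone should keep its geometry and C6 should not epimerise, while both silyl ethers are inert.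

Step 14
Reactants: 26 (6R,10Z,14E)-16-[2-methoxy-3-methyl-5-(triisopropylsilyloxy)phenyl]-2,6,10,14-tetramethyl-2-(triethylsilyloxy)hexadeca-10,14-diene-5,12-dione
Product: 27 (6R,10Z,14E)-2-hydroxy-16-(5-hydroxy-2-methoxy-3-methylphenyl)-2,6,10,14-tetramethylhexadeca-10,14-diene-5,12-dione
Conditions: TBAF, AcOH (1:1), THF, 0 °C to rt
Reagents that add atoms: none
Why: Fluoride-mediated desilylation cleaves the aryl triisopropylsilyl ether and the tertiary triethylsilyl ether in one operation, and buffering with acetic acid should keep phenoxide and fluoride basicity low enough to spare the skipped dienone and the C6 stereocentre.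

**Compound list**

1 | 4-methoxy-3-methylphenol | COc1ccc(O)cc1C | starting material
2 | triisopropyl(4-methoxy-3-methylphenoxy)silane | COc1ccc(O[Si](C(C)C)(C(C)C)C(C)C)cc1C | intermediate
3 | [2-methoxy-3-methyl-5-(triisopropylsilyloxy)phenyl]lithium (not isolated) | COc1c([Li])cc(O[Si](C(C)C)(C(C)C)C(C)C)cc1C | intermediate
4 | [2-methoxy-3-methyl-5-(triisopropylsilyloxy)phenyl]methanol | COc1c(CO)cc(O[Si](C(C)C)(C(C)C)C(C)C)cc1C | intermediate
5 | [3-(chloromethyl)-4-methoxy-5-methylphenoxy]triisopropylsilane | COc1c(CCl)cc(O[Si](C(C)C)(C(C)C)C(C)C)cc1C | intermediate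
6 | (4S)-4-benzyl-3-propanoyl-1,3-oxazolidin-2-one | CCC(=O)N1[C@@H](Cc2ccccc2)COC1=O | starting material
7 | allyl iodide (3-iodoprop-1-ene) | C=CCI | starting material
8 | sodium Z-enolate of 6 (not isolated) | C/C=C(\[O-])N1[C@@H](Cc2ccccc2)COC1=O.[Na+] | intermediate
9 | (4S)-4-benzyl-3-[(2R)-2-methylpent-4-enoyl]-1,3-oxazolidin-2-one | C=CC[C@@H](C)C(=O)N1[C@@H](Cc2ccccc2)COC1=O | intermediate
10 | (2R)-N-methoxy-N,2-dimethylpent-4-enamide | C=CC[C@@H](C)C(=O)N(C)OC | intermediate
11 | but-2-yn-1-ol | CC#CCO | starting material
12 | sodium bis(2-methoxyethoxy)alanate of the trans-hydroaluminated alcohol, a five-membered 1,2-oxaaluminacycle (not isolated) | CC1=CCO[Al-]1(OCCOC)OCCOC.[Na+] | intermediate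
13 | (2Z)-3-iodobut-2-en-1-ol | C/C(I)=C/CO | intermediate
14 | (2R)-5-(9-borabicyclo[3.3.1]nonan-9-yl)-N-methoxy-N,2-dimethylpentanamide (not isolated) | B1(C2CCCC1CCC2)CCC[C@@H](C)C(=O)N(C)OC | intermediate
15 | (2R,6Z)-8-hydroxy-N-methoxy-N,2,6-trimethyloct-6-enamide | OC/C=C(/C)CCC[C@@H](C)C(=O)N(C)OC | intermediate
16 | (2R,6Z)-N-methoxy-N,2,6-trimethyl-8-oxooct-6-enamide | O=C/C=C(/C)CCC[C@@H](C)C(=O)N(C)OC | intermediate
17 | propargyl bromide (3-bromoprop-1-yne) | C#CCBr | starting material
18 | allenylzinc bromide (not isolated) | C=C=C[Zn]Br | intermediate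
19 | (2R,6Z)-8-hydroxy-N-methoxy-N,2,6-trimethylundec-6-en-10-ynamide, both C8 epimers | C#CCC(O)/C=C(/C)CCC[C@@H](C)C(=O)N(C)OC | intermediate
20 | (2R,6Z,10E)-11-(dimethylalumanyl)-8-[(dimethylalumanyl)oxy]-N-methoxy-N,2,6,10-tetramethylundeca-6,10-dienamide (not isolated) | C[Al](C)/C=C(\C)CC(O[Al](C)C)/C=C(/C)CCC[C@@H](C)C(=O)N(C)OC | intermediate
21 | (2R,6Z,10E)-8-hydroxy-N-methoxy-12-[2-methoxy-3-methyl-5-(triisopropylsilyloxy)phenyl]-N,2,6,10-tetramethyldodeca-6,10-dienamide | COc1c(C)cc(O[Si](C(C)C)(C(C)C)C(C)C)cc1C/C=C(\C)CC(O)/C=C(/C)CCC[C@@H](C)C(=O)N(C)OC | intermediate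
22 | 4-bromo-2-methylbutan-2-ol | CC(C)(O)CCBr | starting material
23 | [(4-bromo-2-methylbutan-2-yl)oxy]triethylsilane | CC[Si](CC)(CC)OC(C)(C)CCBr | intermediate
24 | [3-methyl-3-(triethylsilyloxy)butyl]magnesium bromide (not isolated) | CC[Si](CC)(CC)OC(C)(C)CC[Mg]Br | intermediate
25 | (6R,10Z,14E)-12-hydroxy-16-[2-methoxy-3-methyl-5-(triisopropylsilyloxy)phenyl]-2,6,10,14-tetramethyl-2-(triethylsilyloxy)hexadeca-10,14-dien-5-one | COc1c(C)cc(O[Si](C(C)C)(C(C)C)C(C)C)cc1C/C=C(\C)CC(O)/C=C(/C)CCC[C@@H](C)C(=O)CCC(C)(C)O[Si](CC)(CC)CC | intermediate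
26 | (6R,10Z,14E)-16-[2-methoxy-3-methyl-5-(triisopropylsilyloxy)phenyl]-2,6,10,14-tetramethyl-2-(triethylsilyloxy)hexadeca-10,14-diene-5,12-dione | COc1c(C)cc(O[Si](C(C)C)(C(C)C)C(C)C)cc1C/C=C(\C)CC(=O)/C=C(/C)CCC[C@@H](C)C(=O)CCC(C)(C)O[Si](CC)(CC)CC | intermediate
27 | (6R,10Z,14E)-2-hydroxy-16-(5-hydroxy-2-methoxy-3-methylphenyl)-2,6,10,14-tetramethylhexadeca-10,14-diene-5,12-dione | COc1c(C)cc(O)cc1C/C=C(\C)CC(=O)/C=C(/C)CCC[C@@H](C)C(=O)CCC(C)(C)O | target

**Step count and risks**

Total step count: 14. Longest linear sequence: 9 steps (steps 4, 5, 7, 8, 9, 10, 12, 13, 14).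

The three steps most likely to fail:

Step 10. The Lewis-basic Weinreb amide and the aluminium alkoxide may slow the zirconium-catalysed methylalumination. The alkenylalane may lose geometric purity through chelation-driven isomerisation. Methyl instead of alkenyl may be transferred to the benzylpalladium species if AlMe3 is not fully removed. The fallback sets out from 19 and comes back at 21, replacing aluminium by boron and separating the two events. Silylation of 19 (Et3SiCl, imidazole, DMF) should give (2R,6Z)-N-methoxy-N,2,6-trimethyl-8-(triethylsilyloxy)undec-6-en-10-ynamide F1, whose hydroxyl can then no longer protonate a copper–boryl species. Copper-catalysed syn-methylboration (B2pin2, MeI, CuCl, Xantphos, NaOt-Bu, THF, rt) should place boron on the terminal carbon and methyl on the internal one, giving the E-alkenyl pinacolboronate F2. Suzuki–Miyaura coupling of F2 with 5 (Pd(PPh3)4, aq. K3PO4, THF, 60 °C) should give the C8 triethylsilyl ether of 21 F3. Selective removal of the secondary triethylsilyl group (PPTS, MeOH, rt), which should leave the aryl triisopropylsilyl ether untouched, returns 21.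

Step 14. Fluoride or phenoxide basicity may move the 14,15-double bond into conjugation with the C12 ketone, isomerise the 10Z enone to 10E, or epimerise C6 in the finished skipped dienone. The fallback sets out from 25 and comes back at 27 by reversing the order of the last two operations. Buffered TBAF/AcOH desilylation of 25, which has no dienone yet, should give (6R,10Z,14E)-2,12-dihydroxy-16-(5-hydroxy-2-methoxy-3-methylphenyl)-2,6,10,14-tetramethylhexadeca-10,14-dien-5-one F4. The allylic C12 carbinol of F4 is then oxidised last with activated MnO2 in CH2Cl2, a neutral heterogeneous oxidant selective for allylic alcohols that leaves the tertiary hydroxyl alone, to give 27. Tolerance of the free phenol toward MnO2 is the point to watch.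

Step 12. Addition of the Grignard reagent to the α-branched Weinreb amide may be slow in the presence of the magnesium alkoxide, leading to incomplete conversion or enolisation at C6. The fallback sets out from 21 and comes back at 26. Reduction of the Weinreb amide with i-Bu2AlH (THF, −78 °C, one extra equivalent for the hydroxyl) should give (2R,6Z,10E)-8-hydroxy-12-[2-methoxy-3-methyl-5-(triisopropylsilyloxy)phenyl]-2,6,10-trimethyldodeca-6,10-dienal F5, which is used at once. Addition of 24 to this more electrophilic carbonyl should give (6R,10Z,14E)-16-[2-methoxy-3-methyl-5-(triisopropylsilyloxy)phenyl]-2,6,10,14-tetramethyl-2-(triethylsilyloxy)hexadeca-10,14-diene-5,12-diol F6 as a mixture of carbinol epimers. Dess–Martin oxidation of both secondary carbinols at once (NaHCO3, CH2Cl2) converges on 26.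

Further compounds
F1 | step 10 | (2R,6Z)-N-methoxy-N,2,6-trimethyl-8-(triethylsilyloxy)undec-6-en-10-ynamide | C#CCC(O[Si](CC)(CC)CC)/C=C(/C)CCC[C@@H](C)C(=O)N(C)OC
F2 | step 10 | (2R,6Z,10E)-N-methoxy-N,2,6,10-tetramethyl-11-(4,4,5,5-tetramethyl-1,3,2-dioxaborolan-2-yl)-8-(triethylsilyloxy)undeca-6,10-dienamide | CC1(C)OB(OC1(C)C)/C=C(\C)CC(O[Si](CC)(CC)CC)/C=C(/C)CCC[C@@H](C)C(=O)N(C)OC
F3 | step 10 | (2R,6Z,10E)-N-methoxy-12-[2-methoxy-3-methyl-5-(triisopropylsilyloxy)phenyl]-N,2,6,10-tetramethyl-8-(triethylsilyloxy)dodeca-6,10-dienamide | COc1c(C)cc(O[Si](C(C)C)(C(C)C)C(C)C)cc1C/C=C(\C)CC(O[Si](CC)(CC)CC)/C=C(/C)CCC[C@@H](C)C(=O)N(C)OC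
F4 | step 14 | (6R,10Z,14E)-2,12-dihydroxy-16-(5-hydroxy-2-methoxy-3-methylphenyl)-2,6,10,14-tetramethylhexadeca-10,14-dien-5-one | COc1c(C)cc(O)cc1C/C=C(\C)CC(O)/C=C(/C)CCC[C@@H](C)C(=O)CCC(C)(C)O
F5 | step 12 | (2R,6Z,10E)-8-hydroxy-12-[2-methoxy-3-methyl-5-(triisopropylsilyloxy)phenyl]-2,6,10-trimethyldodeca-6,10-dienal | COc1c(C)cc(O[Si](C(C)C)(C(C)C)C(C)C)cc1C/C=C(\C)CC(O)/C=C(/C)CCC[C@@H](C)C=O
F6 | step 12 | (6R,10Z,14E)-16-[2-methoxy-3-methyl-5-(triisopropylsilyloxy)phenyl]-2,6,10,14-tetramethyl-2-(triethylsilyloxy)hexadeca-10,14-diene-5,12-diol | COc1c(C)cc(O[Si](C(C)C)(C(C)C)C(C)C)cc1C/C=C(\C)CC(O)/C=C(/C)CCC[C@@H](C)C(O)CCC(C)(C)O[Si](CC)(CC)CC
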